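**Retrosynthetic overview**
1. The target ⇒ (saponification, HWE olefination) a neopentyl aldehyde. The cyclohexene is closed at its C(Et)=CH bond by ring-closing metathesis, not by the biomimetic intramolecular Diels–Alder reaction.
2. The vicinal quaternary/benzylic stereocentres ⇒ one domino Cu-catalysed vinyl iodide/alcohol C–O coupling and Claisen rearrangement, with chirality relayed from (2R,3Z)-4-phenylbut-3-en-2-ol.
3. Hidden C2 symmetry (cyclopentane core plus the two ethyl-bearing carbons) ⇒ C2-symmetric 1,2-diethynyl-3,5-dimethylcyclopentane. Each alkyne is ethyl-cuprated, one quenched with H+ and one with I2.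
4. The two contra-thermodynamic ring methyls (each cis to its neighbouring carbon substituent) ⇒ twofold 8-aminoquinoline-directed β-C(sp3)–H methylation of the bis-amide of (1R,2R)-cyclopentane-1,2-dicarboxylic acid.
5. Ring order: the cyclopentane is bought and carries both ring-fusion centres. The cyclohexene is formed in the penultimate step.

Assumption: the SMILES is taken as authoritative for all six stereocentres (1R,3R,3aR,4S,5S,7aR; E-enoic acid), and (1R,2R)-cyclopentane-1,2-dicarboxylic acid is bought enantiopure (otherwise obtained by resolving the commercial racemic trans-acid).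

Step 1
Reactants: 1 (1R,2R)-cyclopentane-1,2-dicarboxylic acid; 2 quinolin-8-amine (8-aminoquinoline)
Product: 4 (1R,2R)-N1,N2-di(quinolin-8-yl)cyclopentane-1,2-dicarboxamide, via (1R,2R)-cyclopentane-1,2-dicarbonyl dichloride 3 (not isolated)
Conditions: SOCl2, cat. DMF, PhMe, 70 °C; evaporate; 2 (2.1 equiv), Et3N, CH2Cl2, 0 °C to rt
Reagents that add atoms: none
Why: Amide formation via the acid chloride (Schotten–Baumann type) puts the bidentate directing group on both homotopic carboxyls at once, and the two α-stereocentres are safe because the trans-diacyl arrangement is the thermodynamic one.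

Step 2
Reactants: 4 (1R,2R)-N1,N2-di(quinolin-8-yl)cyclopentane-1,2-dicarboxamide
Product: 5 (1R,2R,3R,5R)-3,5-dimethyl-N1,N2-di(quinolin-8-yl)cyclopentane-1,2-dicarboxamide (C2-symmetric; each methyl cis to the neighbouring amide, the two amides trans)
Conditions: Pd(OAc)2 (20 mol %), MeI (6 equiv), Ag2CO3 (3 equiv), (BnO)2PO2H (40 mol %), t-AmOH, 110 °C, sealed tube
Reagents that add atoms: iodomethane, CI
Why: In this 8-aminoquinoline-directed Pd(II)/Pd(IV) β-C(sp3)–H alkylation each N,N-chelated Pd reaches only the β-methylene C–H cis to its own carbonyl (5,5-fused palladacycle), so MeI oxidative addition and reductive elimination with retention place each methyl cis to its amide, set both contra-thermodynamic C–Me centres (3R,5R) in one operation, and stop at two methyls because no cis β-C–H is left.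

Step 3
Reactants: 5 (1R,2R,3R,5R)-3,5-dimethyl-N1,N2-di(quinolin-8-yl)cyclopentane-1,2-dicarboxamide
Product: 6 di-tert-butyl N,N'-{[(1R,2R,3R,5R)-3,5-dimethylcyclopentane-1,2-diyl]dicarbonyl}bis[N-(quinolin-8-yl)carbamate]
Conditions: Boc2O (5 equiv), cat. DMAP, MeCN, 50 °C
Reagents that add atoms: di-tert-butyl dicarbonate, CC(C)(C)OC(=O)OC(=O)OC(C)(C)C
Why: N-Boc activation (N-acylation) turns the inert secondary amides into twisted, imide-like acyl donors under essentially neutral conditions that touch no stereocentre.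

Step 4
Reactants: 6 bis(N-Boc) bis-amide
Product: 7 [(1R,2R,3R,5R)-3,5-dimethylcyclopentane-1,2-diyl]dimethanol
Conditions: LiBH4, THF/MeOH (20:1), 0 °C to rt
Reagents that add atoms: none
Why: Borohydride reduction of an N-acyl carbamate attacks the more electrophilic acyl carbonyl and expels the carbamate anion, and the transient aldehyde is reduced faster than it can enolise, so all four centres are kept.

Step 5
Reactants: 7 [(1R,2R,3R,5R)-3,5-dimethylcyclopentane-1,2-diyl]dimethanol
Product: 8 (1R,2R,3R,5R)-3,5-dimethylcyclopentane-1,2-dicarbaldehyde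
Conditions: Dess–Martin periodinane (2.4 equiv), CH2Cl2, 0 °C to rt; used at once
Reagents that add atoms: none
Why: Dess–Martin oxidation is non-basic, and a single α-epimerisation would be uphill (three contiguous cis substituents), so the cis-methyl/formyl relationships survive.

Step 6
Reactants: 8 (1R,2R,3R,5R)-3,5-dimethylcyclopentane-1,2-dicarbaldehyde
Product: 9 (1R,2R,3R,5R)-1,2-diethynyl-3,5-dimethylcyclopentane
Conditions: TMSCHN2 (2.6 equiv), n-BuLi (2.6 equiv), THF, −78 °C; add 8; −78 °C to rt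
Reagents that add atoms: (trimethylsilyl)diazomethane, C[Si](C)(C)C=[N+]=[N-]
Why: In the Colvin rearrangement (Seyferth–Gilbert-type homologation) addition at −78 °C outruns enolisation, and Peterson-type loss of silanolate, loss of N2 and a 1,2-H shift give the terminal alkynes without touching the α-centres.

Step 7
Reactants: 9 (1R,2R,3R,5R)-1,2-diethynyl-3,5-dimethylcyclopentane
Product: 11 (1R,2R,3R,5R)-1-(but-1-en-2-yl)-2-ethynyl-3,5-dimethylcyclopentane, via {(1E)-2-[(1R,2R,3R,5R)-2-ethynyl-3,5-dimethylcyclopentyl]but-1-en-1-yl}copper 10 (not isolated)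
Conditions: EtMgBr (1.0 equiv), CuBr·SMe2 (1.0 equiv), Et2O/Me2S, −45 to −20 °C; sat. aq NH4Cl; recovered 9 recycled
Reagents that add atoms: ethylmagnesium bromide, CC[Mg]Br
Why: Normant carbocupration adds Et–Cu syn with ethyl on the internal carbon, and because the two alkynes of C2-symmetric 9 are homotopic, mono-addition (statistical, at most about 50 % per pass) followed by protonolysis gives one single 1-ethylvinyl compound.

Step 8
Reactants: 11 (1R,2R,3R,5R)-1-(but-1-en-2-yl)-2-ethynyl-3,5-dimethylcyclopentane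
Product: 13 (1R,2R,3R,5R)-1-(but-1-en-2-yl)-2-[(1E)-1-iodobut-1-en-2-yl]-3,5-dimethylcyclopentane (iodine cis to ethyl, trans to the ring), via {(1E)-2-[(1R,2R,3R,5R)-2-(but-1-en-2-yl)-3,5-dimethylcyclopentyl]but-1-en-1-yl}copper 12 (not isolated)
Conditions: EtMgBr, CuBr·SMe2 (1.5 equiv each), Et2O/Me2S, −45 to −20 °C; I2, THF, −45 to 0 °C
Reagents that add atoms: ethylmagnesium bromide, CC[Mg]Br; iodine, II
Why: A second Normant carbocupration (syn, ethyl to the internal carbon, the 1,1-disubstituted alkene is inert) followed by iodinolysis with retention fixes the trisubstituted vinyl iodide geometry that later encodes the quaternary centre.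

Step 9
Reactants: 14 4-phenylbut-3-yn-2-one
Product: 15 (2R)-4-phenylbut-3-yn-2-ol
Conditions: RuCl[(R,R)-TsDPEN](p-cymene) (0.5 mol %), i-PrOH, rt
Reagents that add atoms: none
Why: Noyori asymmetric transfer hydrogenation of an ynone treats the alkynyl group as the π-substituent, so the (R,R)-catalyst delivers hydride to give the (R)-propargylic alcohol in high ee without touching the triple bond.

Step 10
Reactants: 15 (2R)-4-phenylbut-3-yn-2-ol
Product: 16 (2R,3Z)-4-phenylbut-3-en-2-ol
Conditions: H2 (1 atm), Lindlar catalyst, quinoline, EtOAc, rt, stopped at 1 equiv H2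
Reagents that add atoms: none
Why: Lindlar semihydrogenation adds H2 syn to give the Z-styrenyl alcohol with the carbinol centre untouched.

Step 11
Reactants: 13 (1R,2R,3R,5R)-1-(but-1-en-2-yl)-2-[(1E)-1-iodobut-1-en-2-yl]-3,5-dimethylcyclopentane; 16 (2R,3Z)-4-phenylbut-3-en-2-ol
Product: 18 (2R,3S,4E)-2-[(1R,2R,3R,5R)-2-(but-1-en-2-yl)-3,5-dimethylcyclopentyl]-2-ethyl-3-phenylhex-4-enal, via (1R,2R,3R,5R)-1-(but-1-en-2-yl)-3,5-dimethyl-2-[(1E)-1-{[(2R,3Z)-4-phenylbut-3-en-2-yl]oxy}but-1-en-2-yl]cyclopentane 17 (not isolated)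
Conditions: CuI (15 mol %), 3,4,7,8-tetramethyl-1,10-phenanthroline (30 mol %), Cs2CO3 (1.5 equiv), o-xylene, 120 to 140 °C
Reagents that add atoms: none
Why: Ullmann-type Cu(I) vinylic C–O coupling keeps the iodide geometry and the resulting allyl vinyl ether undergoes an aliphatic Claisen [3,3] rearrangement through a chair with the carbinol methyl equatorial (the axial alternative clashes with the cis-phenyl, A1,3 strain), so the (R)-carbinol is relayed suprafacially to the (S)-benzylic carbon, and the fixed enol-ether geometry (O cis to ethyl) paired with the Z-styrene puts Ph and Et on the same side of the future ring and gives the (R)-quaternary aldehyde carbon under reagent rather than substrate control.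

Step 12
Reactants: 18 (2R,3S,4E)-2-[(1R,2R,3R,5R)-2-(but-1-en-2-yl)-3,5-dimethylcyclopentyl]-2-ethyl-3-phenylhex-4-enal
Product: 19 ethyl (2E,4S,5S,6E)-4-[(1R,2R,3R,5R)-2-(but-1-en-2-yl)-3,5-dimethylcyclopentyl]-4-ethyl-2-methyl-5-phenylocta-2,6-dienoate
Conditions: triethyl 2-phosphonopropionate (3 equiv), NaH, THF, 0 °C to 60 °C
Reagents that add atoms: triethyl 2-phosphonopropionate, CCOC(=O)C(C)P(=O)(OCC)OCC
Why: In the Horner–Wadsworth–Emmons olefination the small, reactive phosphonate anion still adds to the non-enolisable neopentyl aldehyde, whose bulk enforces the E-trisubstituted enoate, and it is done before ring closure because the aldehyde becomes axial and more shielded afterwards.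

Step 13
Reactants: 19 ethyl (2E,4S,5S,6E)-4-[(1R,2R,3R,5R)-2-(but-1-en-2-yl)-3,5-dimethylcyclopentyl]-4-ethyl-2-methyl-5-phenylocta-2,6-dienoate
Product: 20 ethyl (2E)-3-[(1R,3R,3aR,4S,5S,7aR)-4,7-diethyl-1,3-dimethyl-5-phenyl-2,3,3a,4,5,7a-hexahydro-1H-inden-4-yl]-2-methylprop-2-enoate
Conditions: Hoveyda–Grubbs II (10 mol %), PhMe (2 mM), 80 °C, N2 sparge
Reagents that add atoms: none
Why: Ring-closing metathesis of the propenyl and 1-ethylvinyl groups closes the trans-fused cyclohexene at its trisubstituted C=C with loss of propene, creates no stereocentre, leaves the electron-poor trisubstituted enoate alone, and has no viable competitor because the alternative closures would give a cyclobutene or a trans-bicyclo[3.3.0]octene.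

Step 14
Reactants: 20 ethyl ester of the target
Product: 22 (2E)-3-[(1R,3R,3aR,4S,5S,7aR)-4,7-diethyl-1,3-dimethyl-5-phenyl-2,3,3a,4,5,7a-hexahydro-1H-inden-4-yl]-2-methylprop-2-enoic acid, via its lithium salt 21 (not isolated)
Conditions: LiOH, THF/MeOH/H2O, 50 °C; then 1 M HCl
Reagents that add atoms: lithium hydroxide, [Li+].[OH-]
Why: Saponification (BAc2) of the unhindered side-chain ester touches no epimerisable centre and does not isomerise the α-methyl E-enoate.

**Compound list**
1 | (1R,2R)-cyclopentane-1,2-dicarboxylic acid | OC(=O)[C@H]1[C@H](C(=O)O)CCC1 | starting material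
2 | quinolin-8-amine | Nc1cccc2cccnc12 | starting material
3 | (1R,2R)-cyclopentane-1,2-dicarbonyl dichloride | ClC(=O)[C@H]1[C@H](C(=O)Cl)CCC1 | intermediate
4 | (1R,2R)-N1,N2-di(quinolin-8-yl)cyclopentane-1,2-dicarboxamide | O=C(Nc1cccc2cccnc12)[C@H]3[C@H](C(=O)Nc4cccc5cccnc45)CCC3 | intermediate
5 | (1R,2R,3R,5R)-3,5-dimethyl-N1,N2-di(quinolin-8-yl)cyclopentane-1,2-dicarboxamide | O=C(Nc1cccc2cccnc12)[C@H]3[C@H](C(=O)Nc4cccc5cccnc45)[C@H](C)C[C@H]3C | intermediate
6 | di-tert-butyl N,N'-{[(1R,2R,3R,5R)-3,5-dimethylcyclopentane-1,2-diyl]dicarbonyl}bis[N-(quinolin-8-yl)carbamate] | O=C(N(C(=O)OC(C)(C)C)c1cccc2cccnc12)[C@H]3[C@H](C(=O)N(C(=O)OC(C)(C)C)c4cccc5cccnc45)[C@H](C)C[C@H]3C | intermediate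
7 | [(1R,2R,3R,5R)-3,5-dimethylcyclopentane-1,2-diyl]dimethanol | OC[C@H]1[C@H](CO)[C@H](C)C[C@H]1C | intermediate
8 | (1R,2R,3R,5R)-3,5-dimethylcyclopentane-1,2-dicarbaldehyde | O=C[C@H]1[C@H](C=O)[C@H](C)C[C@H]1C | intermediate
9 | (1R,2R,3R,5R)-1,2-diethynyl-3,5-dimethylcyclopentane | C#C[C@H]1[C@H](C#C)[C@H](C)C[C@H]1C | intermediate
10 | {(1E)-2-[(1R,2R,3R,5R)-2-ethynyl-3,5-dimethylcyclopentyl]but-1-en-1-yl}copper | C#C[C@H]1[C@H](/C(CC)=C/[Cu])[C@H](C)C[C@H]1C | intermediate
11 | (1R,2R,3R,5R)-1-(but-1-en-2-yl)-2-ethynyl-3,5-dimethylcyclopentane | C#C[C@H]1[C@H](C(=C)CC)[C@H](C)C[C@H]1C | intermediate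
12 | {(1E)-2-[(1R,2R,3R,5R)-2-(but-1-en-2-yl)-3,5-dimethylcyclopentyl]but-1-en-1-yl}copper | [Cu]/C=C(\CC)[C@H]1[C@H](C(=C)CC)[C@H](C)C[C@H]1C | intermediate
13 | (1R,2R,3R,5R)-1-(but-1-en-2-yl)-2-[(1E)-1-iodobut-1-en-2-yl]-3,5-dimethylcyclopentane | I/C=C(\CC)[C@H]1[C@H](C(=C)CC)[C@H](C)C[C@H]1C | intermediate
14 | 4-phenylbut-3-yn-2-one | CC(=O)C#Cc1ccccc1 | starting material
15 | (2R)-4-phenylbut-3-yn-2-ol | C[C@@H](O)C#Cc1ccccc1 | intermediate
16 | (2R,3Z)-4-phenylbut-3-en-2-ol | C[C@@H](O)/C=C\c1ccccc1 | intermediate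
17 | (1R,2R,3R,5R)-1-(but-1-en-2-yl)-3,5-dimethyl-2-[(1E)-1-{[(2R,3Z)-4-phenylbut-3-en-2-yl]oxy}but-1-en-2-yl]cyclopentane | C[C@@H](O/C=C(\CC)[C@H]1[C@H](C(=C)CC)[C@H](C)C[C@H]1C)/C=C\c2ccccc2 | intermediate
18 | (2R,3S,4E)-2-[(1R,2R,3R,5R)-2-(but-1-en-2-yl)-3,5-dimethylcyclopentyl]-2-ethyl-3-phenylhex-4-enal | C/C=C/[C@@H](c1ccccc1)[C@@](C=O)(CC)[C@H]2[C@H](C(=C)CC)[C@H](C)C[C@H]2C | intermediate
19 | ethyl (2E,4S,5S,6E)-4-[(1R,2R,3R,5R)-2-(but-1-en-2-yl)-3,5-dimethylcyclopentyl]-4-ethyl-2-methyl-5-phenylocta-2,6-dienoate | C/C=C/[C@@H](c1ccccc1)[C@@](/C=C(\C)C(=O)OCC)(CC)[C@H]2[C@H](C(=C)CC)[C@H](C)C[C@H]2C | intermediate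
20 | ethyl (2E)-3-[(1R,3R,3aR,4S,5S,7aR)-4,7-diethyl-1,3-dimethyl-5-phenyl-2,3,3a,4,5,7a-hexahydro-1H-inden-4-yl]-2-methylprop-2-enoate | CCC1=C[C@@H](c2ccccc2)[C@@](/C=C(\C)C(=O)OCC)(CC)[C@H]2[C@H]1[C@H](C)C[C@H]2C | intermediate
21 | lithium salt of the target | CCC1=C[C@@H](c2ccccc2)[C@@](/C=C(\C)C(=O)[O-])(CC)[C@H]2[C@H]1[C@H](C)C[C@H]2C.[Li+] | intermediate
22 | (2E)-3-[(1R,3R,3aR,4S,5S,7aR)-4,7-diethyl-1,3-dimethyl-5-phenyl-2,3,3a,4,5,7a-hexahydro-1H-inden-4-yl]-2-methylprop-2-enoic acid | CCC1=C[C@@H](c2ccccc2)[C@@](/C=C(\C)C(=O)O)(CC)[C@H]2[C@H]1[C@H](C)C[C@H]2C | target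

**Step count:** 14 steps in total. The longest linear sequence is 12 steps (steps 1–8 and 11–14). Steps 9–10 make the side fragment.

**The three steps most likely to fail**

**Step 2 (twofold C–H methylation).** The vicinal bis-amide may sequester Pd(II) as a tetradentate N4 chelate, and two methylene activations are needed.
- The fallback sets out from 1 and comes back at 7. It replaces the bidentate auxiliary with weak-coordination, ligand-enabled C–H activation.
- Acid chloride 3, made from 1 as in step 1, is condensed with 2,3,5,6-tetrafluoro-4-(trifluoromethyl)aniline and Et3N. This gives (1R,2R)-N1,N2-bis[2,3,5,6-tetrafluoro-4-(trifluoromethyl)phenyl]cyclopentane-1,2-dicarboxamide F1.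
- Its monodentate amidates cannot form the N4 chelate. Pd(OAc)2 with a 2-alkoxyquinoline ligand, methylboronic acid, Ag2CO3 and benzoquinone couples at the cis β-methylene C–H in a Pd(II)/Pd(0) manifold. The product is (1R,2R,3R,5R)-3,5-dimethyl-N1,N2-bis[2,3,5,6-tetrafluoro-4-(trifluoromethyl)phenyl]cyclopentane-1,2-dicarboxamide F2.
- BF3·OEt2 in MeOH at 90 °C gives dimethyl (1R,2R,3R,5R)-3,5-dimethylcyclopentane-1,2-dicarboxylate F3, and LiAlH4 reduces this to 7.

**Step 11 (domino C–O coupling/Claisen).** A hindered trisubstituted iodide meets a secondary alcohol, and the chair carries axial Ph and Et.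
- The fallback sets out from 11 and comes back at 20. It replaces the sigmatropic step with enamine/Ir-π-allyl dual catalysis.
- Alkenylcopper 12, made from 11 as in step 8, is oxidised with t-BuOOLi (oxenoid oxidation to the enolate) and protonated. This gives 2-[(1R,2R,3R,5R)-2-(but-1-en-2-yl)-3,5-dimethylcyclopentyl]butanal F4, whose α-epimers are irrelevant.
- [Ir(cod)Cl]2 with a chiral phosphoramidite–olefin ligand, a cinchona-derived primary amine and Cl3CCO2H couple the enamine of F4 with racemic 1-phenylprop-2-en-1-ol at the branched allyl terminus.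
- The ligand enantiomer sets the (S)-benzylic carbon and the amine pseudo-enantiomer sets the (R)-quaternary carbon. The product is (2R,3S)-2-[(1R,2R,3R,5R)-2-(but-1-en-2-yl)-3,5-dimethylcyclopentyl]-2-ethyl-3-phenylpent-4-enal F5.
- Olefination as in step 12 gives ethyl (2E,4S,5S)-4-[(1R,2R,3R,5R)-2-(but-1-en-2-yl)-3,5-dimethylcyclopentyl]-4-ethyl-2-methyl-5-phenylhepta-2,6-dienoate F6. Metathesis as in step 13 then gives 20.

**Step 13 (RCM).** The 1-ethylvinyl group is flanked by a cis-methyl, the product carries allylic strain between that methyl and the ring ethyl, and above about 100 °C the 1,5-diene of 19 could undergo a Cope rearrangement.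
- The fallback sets out from 19 and comes back at 20. It uses carbonyl coupling in place of olefin metathesis.
- Ozonolysis (O3, CH2Cl2, −78 °C, Sudan III end point; Me2S) cleaves the two electron-rich alkenes and spares the enoate. This gives ethyl (2E,4S,5S)-4-[(1R,2R,3R,5R)-3,5-dimethyl-2-propanoylcyclopentyl]-4-ethyl-2-methyl-6-oxo-5-phenylhex-2-enoate F7.
- F7 is used at once because its benzylic α-centre is epimerisable. It is closed by an intramolecular McMurry coupling (TiCl3(DME)1.5, Zn–Cu, DME, reflux, slow addition) to 20. The enoate is the group at risk in this coupling.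

**Further compounds**
F1 | step 2 | (1R,2R)-N1,N2-bis[2,3,5,6-tetrafluoro-4-(trifluoromethyl)phenyl]cyclopentane-1,2-dicarboxamide | O=C(Nc1c(F)c(F)c(C(F)(F)F)c(F)c1F)[C@H]3[C@H](C(=O)Nc2c(F)c(F)c(C(F)(F)F)c(F)c2F)CCC3
F2 | step 2 | (1R,2R,3R,5R)-3,5-dimethyl-N1,N2-bis[2,3,5,6-tetrafluoro-4-(trifluoromethyl)phenyl]cyclopentane-1,2-dicarboxamide | O=C(Nc1c(F)c(F)c(C(F)(F)F)c(F)c1F)[C@H]3[C@H](C(=O)Nc2c(F)c(F)c(C(F)(F)F)c(F)c2F)[C@H](C)C[C@H]3C
F3 | step 2 | dimethyl (1R,2R,3R,5R)-3,5-dimethylcyclopentane-1,2-dicarboxylate | COC(=O)[C@H]1[C@H](C(=O)OC)[C@H](C)C[C@H]1C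
F4 | step 11 | 2-[(1R,2R,3R,5R)-2-(but-1-en-2-yl)-3,5-dimethylcyclopentyl]butanal (α-epimers) | O=CC(CC)[C@H]1[C@H](C(=C)CC)[C@H](C)C[C@H]1C
F5 | step 11 | (2R,3S)-2-[(1R,2R,3R,5R)-2-(but-1-en-2-yl)-3,5-dimethylcyclopentyl]-2-ethyl-3-phenylpent-4-enal | C=C[C@@H](c1ccccc1)[C@@](C=O)(CC)[C@H]2[C@H](C(=C)CC)[C@H](C)C[C@H]2C
F6 | step 11 | ethyl (2E,4S,5S)-4-[(1R,2R,3R,5R)-2-(but-1-en-2-yl)-3,5-dimethylcyclopentyl]-4-ethyl-2-methyl-5-phenylhepta-2,6-dienoate | C=C[C@@H](c1ccccc1)[C@@](/C=C(\C)C(=O)OCC)(CC)[C@H]2[C@H](C(=C)CC)[C@H](C)C[C@H]2C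
F7 | step 13 | ethyl (2E,4S,5S)-4-[(1R,2R,3R,5R)-3,5-dimethyl-2-propanoylcyclopentyl]-4-ethyl-2-methyl-6-oxo-5-phenylhex-2-enoate | O=C[C@@H](c1ccccc1)[C@@](/C=C(\C)C(=O)OCC)(CC)[C@H]2[C@H](C(=O)CC)[C@H](C)C[C@H]2C
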